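Ring B (methoxy-bearing dioxine: O1, O2, C3 carrying the acetate arm, C4=C5, ketal C6) is read as the cyclic methyl peroxyketal of a γ-hydroperoxy enone; its C3 is then the α-carbon of an aldehyde whose carbonyl carbon is C4. The key step exploits this: amine-catalysed singlet-oxygen α-hydroperoxidation of methyl 4-oxobutanoate forges the O2–C3 bond enantioselectively and, in the same flask, an acyl ylide carrying preformed ring A olefinates that aldehyde, creating the C4=C5 double bond. Its precursors are an achiral aldehyde ester, dioxygen and an ylide, with no ring B present. Ring A (propyl-bearing dioxine) arises earlier by double SN2 of hydrogen peroxide on a pseudo-meso (Z)-ene-1,4-diol bis-mesylate; photoisomerisation and ketalisation finally close ring B.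

Key step: step 12

Remark: the ketal carbon C6 of ring B is taken to equilibrate in acidic methanol through its peroxycarbenium ion, so its configuration is set in the last step by equilibration, separation of the two epimers and recycling of the unwanted one.

Step 1
Reactants: 1 bis(trimethylsilyl)acetylene; 2 butanoyl chloride
Product: 3 1-(trimethylsilyl)hex-1-yn-3-one
Conditions: AlCl3, CH2Cl2, 0 °C
Reagents that add atoms: none
Why: Friedel–Crafts-type acylative desilylation: the AlCl3-activated acid chloride attacks the alkynylsilane ipso to silicon and loss of Me3SiCl gives the ynone, which is deactivated toward a second acylation.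

Step 2
Reactants: 3 1-(trimethylsilyl)hex-1-yn-3-one
Product: 4 (3R)-1-(trimethylsilyl)hex-1-yn-3-ol
Conditions: RuCl[(R,R)-TsDPEN](p-cymene) (1 mol %), iPrOH, rt
Reagents that add atoms: none
Why: Noyori asymmetric transfer hydrogenation of an alkynyl ketone: the (R,R)-TsDPEN ruthenium hydride differentiates the alkynyl from the alkyl flank in its six-membered hydride/proton transfer transition state and should set the (3R) carbinol, the future propyl-bearing carbon of ring A before inversion.

Step 3
Reactants: 5 5-tert-butoxy-5-oxopentanoic acid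
Product: 6 tert-butyl 5-[methoxy(methyl)amino]-5-oxopentanoate
Conditions: CDI, CH2Cl2, rt; then MeNHOMe·HCl, rt
Reagents that add atoms: N,O-dimethylhydroxylamine hydrochloride, CNOC.Cl
Why: Weinreb amide formation through the acyl imidazolide is mild enough to leave the tert-butyl ester intact and provides an acyl donor that stops at the ketone stage.

Step 4
Reactants: 4 (3R)-1-(trimethylsilyl)hex-1-yn-3-ol; 6 tert-butyl 5-[methoxy(methyl)amino]-5-oxopentanoate
Product: 7 tert-butyl (8R)-8-hydroxy-5-oxoundec-6-ynoate
Conditions: 4, MeLi·LiBr (2.05 equiv), THF, −78 °C → rt; then 6, −78 → −20 °C; aq NH4Cl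
Reagents that add atoms: none
Why: Desilylative lithiation followed by Weinreb ketone synthesis: the first equivalent of MeLi forms the alkoxide, the second cleaves the C(sp)–Si bond to the lithium acetylide, which adds once to 6 through the chelated tetrahedral intermediate and spares the hindered tert-butyl ester, the (8R) centre not being touched.

Step 5
Reactants: 7 tert-butyl (8R)-8-hydroxy-5-oxoundec-6-ynoate
Product: 8 tert-butyl (5S,8R)-5,8-dihydroxyundec-6-ynoate
Conditions: RuCl[(S,S)-TsDPEN](p-cymene) (1 mol %), iPrOH, rt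
Reagents that add atoms: none
Why: A second Noyori asymmetric transfer hydrogenation, now with the enantiomeric (S,S)-catalyst, should reduce the ynone under catalyst control to the (5S) carbinol, which gives the pseudo-meso (unlike) diol needed for a cis-disubstituted ring A.

Step 6
Reactants: 8 tert-butyl (5S,8R)-5,8-dihydroxyundec-6-ynoate
Product: 9 tert-butyl (5S,6Z,8R)-5,8-dihydroxyundec-6-enoate
Conditions: H2 (1 atm), Pd/CaCO3 poisoned with Pb(OAc)2 (Lindlar catalyst), quinoline, EtOAc, rt
Reagents that add atoms: none
Why: Lindlar semihydrogenation adds hydrogen syn to the alkyne only and so fixes the Z-alkene that lets the two carbinol carbons reach each other in a six-membered ring, no stereocentre being touched.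

Step 7
Reactants: 9 tert-butyl (5S,6Z,8R)-5,8-dihydroxyundec-6-enoate
Product: 10 tert-butyl (5S,6Z,8R)-5,8-bis(methanesulfonyloxy)undec-6-enoate
Conditions: MsCl, Et3N, CH2Cl2, −30 °C; used crude at once
Reagents that add atoms: methanesulfonyl chloride, CS(Cl)(=O)=O
Why: O-Sulfonylation proceeds with retention at both carbinol carbons and turns them into leaving groups, low temperature and immediate use limiting ionisation of the allylic mesylates.

Step 8
Reactants: 10 tert-butyl (5S,6Z,8R)-5,8-bis(methanesulfonyloxy)undec-6-enoate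
Product: 11 tert-butyl 4-[(3R,6S)-6-propyl-3,6-dihydro-1,2-dioxin-3-yl]butanoate
Conditions: 50% aq H2O2 (excess), KOH, MeOH–THF, 0 °C
Reagents that add atoms: hydrogen peroxide, OO
Why: Double SN2 peroxide synthesis: hydroperoxide anion displaces one allylic mesylate and the allylic hydroperoxide so formed closes ring A by 6-exo-tet displacement of the second (an SN2' closure would need a four-membered ring), each with inversion, so (5S,8R) becomes the cis (3R,6S) dioxine.

Step 9
Reactants: 11 tert-butyl 4-[(3R,6S)-6-propyl-3,6-dihydro-1,2-dioxin-3-yl]butanoate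
Product: 12 4-[(3R,6S)-6-propyl-3,6-dihydro-1,2-dioxin-3-yl]butanoic acid
Conditions: TFA, CH2Cl2, 0 °C
Reagents that add atoms: none
Why: Acidolysis of the tert-butyl ester (loss of 2-methylpropene through the tert-butyl cation) frees the carboxylic acid under conditions that a dialkyl peroxide should tolerate.

Step 10
Reactants: 12 4-[(3R,6S)-6-propyl-3,6-dihydro-1,2-dioxin-3-yl]butanoic acid; 13 tert-butyl 2-(triphenyl-λ5-phosphanylidene)acetate
Product: 14 tert-butyl 3-oxo-6-[(3R,6S)-6-propyl-3,6-dihydro-1,2-dioxin-3-yl]-2-(triphenyl-λ5-phosphanylidene)hexanoate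
Conditions: EDC·HCl, DMAP (cat.), CH2Cl2, 0 °C → rt
Reagents that add atoms: none
Why: Carbodiimide-mediated C-acylation of a stabilised phosphorus ylide: the activated acid acylates the ylide carbon of 13 and proton loss gives the doubly stabilised keto ester ylide, a route to the acyl ylide that avoids the phosphines and strong bases that would attack ring A.

Step 11
Reactants: 14 tert-butyl 3-oxo-6-[(3R,6S)-6-propyl-3,6-dihydro-1,2-dioxin-3-yl]-2-(triphenyl-λ5-phosphanylidene)hexanoate
Product: 16 5-[(3R,6S)-6-propyl-3,6-dihydro-1,2-dioxin-3-yl]-1-(triphenyl-λ5-phosphanylidene)pentan-2-one, via acylmethylphosphonium trifluoroacetate 15 (not isolated)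
Conditions: TFA, CH2Cl2, rt; then aq NaHCO3
Reagents that add atoms: none
Why: Acidolysis of the tert-butyl ester gives a β-keto acid that loses CO2 at once to the acylmethylphosphonium salt 15, which bicarbonate deprotonates to the stabilised acyl ylide (dealkoxycarbonylation of a keto ester ylide).

Step 12
Reactants: 17 methyl 4-oxobutanoate; 16 5-[(3R,6S)-6-propyl-3,6-dihydro-1,2-dioxin-3-yl]-1-(triphenyl-λ5-phosphanylidene)pentan-2-one
Product: 19 methyl (3R,4E)-3-hydroperoxy-6-oxo-9-[(3R,6S)-6-propyl-3,6-dihydro-1,2-dioxin-3-yl]non-4-enoate, via α-hydroperoxy aldehyde 18 (not isolated)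
Conditions: 17, (R)-2-[diphenyl(trimethylsilyloxy)methyl]pyrrolidine (20 mol %), PhCO2H (20 mol %), tetraphenylporphyrin (cat.), O2, visible light, CHCl3, −20 °C; then N2 purge, dark, 16, CH2Cl2, −20 → 0 °C
Reagents that add atoms: dioxygen, O=O
Why: Proposed new method: the (R)-diphenylprolinol silyl ether condenses with 17 to the anti-(E)-enamine, whose nucleophilic α-carbon (ring B C3) is attacked by photogenerated singlet oxygen, and the peroxy-iminium zwitterion is protonated by benzoic acid and hydrolysed to 18, which forms the O2–C3 bond; with the lamp off and oxygen purged, the neutral stabilised acyl ylide 16 then olefinates the aldehyde carbon of 18 through an oxaphosphetane (Wittig reaction), which forms the C4=C5 double bond between two carbons that were not bonded before. The closest known reaction types are the amine-catalysed asymmetric α-oxidation of aldehydes with singlet oxygen and the one-pot organocatalytic α-aminoxylation/olefination of aldehydes; new is the olefination of a free α-hydroperoxy aldehyde in the same flask. No ring is closed in this step, since the E-enone 19 cannot cyclise until step 13. The new stereocentre (3R) is controlled by the catalyst: the diphenyl(silyloxy)methyl group shields one face of the enamine, so oxygen should add to the opposite face. The step needs α-hydroperoxidation to win over [2+2] cleavage of the enamine (acid co-catalyst, −20 °C) and needs the ylide to react only with the aldehyde, which its weak basicity and non-reducing pentavalent phosphorus should secure with respect to the hydroperoxide and ring A. E-selectivity follows from the stabilised ylide and is corrected in step 13.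

Step 13
Reactants: 19 methyl (3R,4E)-3-hydroperoxy-6-oxo-9-[(3R,6S)-6-propyl-3,6-dihydro-1,2-dioxin-3-yl]non-4-enoate
Product: 22 methyl 2-[(3R,6S)-6-methoxy-6-{3-[(3R,6S)-6-propyl-3,6-dihydro-1,2-dioxin-3-yl]propyl}-3,6-dihydro-1,2-dioxin-3-yl]acetate, via Z-enone 20 (not isolated), via dioxinol 21 (not isolated)
Conditions: hν (350 nm), MeOH, PPTS (cat.), rt; separate the C6 epimers; return the (6R) epimer to PPTS/MeOH
Reagents that add atoms: methanol, CO
Why: Photochemical E→Z isomerisation of the enone becomes irreversible because the Z isomer 20 is trapped by 6-exo-trig addition of the hydroperoxide OH to the ketone (dioxinol 21, chromophore lost), and acid-catalysed exchange with methanol through the peroxycarbenium ion gives the methyl peroxyketal, in which C3 is untouched and C6 equilibrates, so that the (6S) epimer (OMe trans to the acetate arm) is isolated and the (6R) epimer is re-equilibrated.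

Compound list
1 | bis(trimethylsilyl)acetylene | C[Si](C)(C)C#C[Si](C)(C)C | starting material
2 | butanoyl chloride | CCCC(=O)Cl | starting material
3 | 1-(trimethylsilyl)hex-1-yn-3-one | CCCC(=O)C#C[Si](C)(C)C | intermediate
4 | (3R)-1-(trimethylsilyl)hex-1-yn-3-ol | CCC[C@@H](O)C#C[Si](C)(C)C | intermediate
5 | 5-tert-butoxy-5-oxopentanoic acid | CC(C)(C)OC(=O)CCCC(=O)O | starting material
6 | tert-butyl 5-[methoxy(methyl)amino]-5-oxopentanoate | CON(C)C(=O)CCCC(=O)OC(C)(C)C | intermediate
7 | tert-butyl (8R)-8-hydroxy-5-oxoundec-6-ynoate | CCC[C@@H](O)C#CC(=O)CCCC(=O)OC(C)(C)C | intermediate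
8 | tert-butyl (5S,8R)-5,8-dihydroxyundec-6-ynoate | CCC[C@@H](O)C#C[C@@H](O)CCCC(=O)OC(C)(C)C | intermediate
9 | tert-butyl (5S,6Z,8R)-5,8-dihydroxyundec-6-enoate | CCC[C@@H](O)/C=C\[C@@H](O)CCCC(=O)OC(C)(C)C | intermediate
10 | tert-butyl (5S,6Z,8R)-5,8-bis(methanesulfonyloxy)undec-6-enoate | CCC[C@@H](OS(C)(=O)=O)/C=C\[C@@H](OS(C)(=O)=O)CCCC(=O)OC(C)(C)C | intermediate
11 | tert-butyl 4-[(3R,6S)-6-propyl-3,6-dihydro-1,2-dioxin-3-yl]butanoate | CCC[C@H]1C=C[C@@H](CCCC(=O)OC(C)(C)C)OO1 | intermediate
12 | 4-[(3R,6S)-6-propyl-3,6-dihydro-1,2-dioxin-3-yl]butanoic acid | CCC[C@H]1C=C[C@@H](CCCC(=O)O)OO1 | intermediate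
13 | tert-butyl 2-(triphenyl-λ5-phosphanylidene)acetate | CC(C)(C)OC(=O)C=P(c1ccccc1)(c1ccccc1)c1ccccc1 | starting material
14 | tert-butyl 3-oxo-6-[(3R,6S)-6-propyl-3,6-dihydro-1,2-dioxin-3-yl]-2-(triphenyl-λ5-phosphanylidene)hexanoate | CCC[C@H]1C=C[C@@H](CCCC(=O)C(C(=O)OC(C)(C)C)=P(c2ccccc2)(c2ccccc2)c2ccccc2)OO1 | intermediate
15 | triphenyl{2-oxo-5-[(3R,6S)-6-propyl-3,6-dihydro-1,2-dioxin-3-yl]pentyl}phosphonium trifluoroacetate | CCC[C@H]1C=C[C@@H](CCCC(=O)C[P+](c2ccccc2)(c2ccccc2)c2ccccc2)OO1.[O-]C(=O)C(F)(F)F | intermediate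
16 | 5-[(3R,6S)-6-propyl-3,6-dihydro-1,2-dioxin-3-yl]-1-(triphenyl-λ5-phosphanylidene)pentan-2-one | CCC[C@H]1C=C[C@@H](CCCC(=O)C=P(c2ccccc2)(c2ccccc2)c2ccccc2)OO1 | intermediate
17 | methyl 4-oxobutanoate | COC(=O)CCC=O | starting material
18 | methyl (3R)-3-hydroperoxy-4-oxobutanoate | COC(=O)C[C@@H](OO)C=O | intermediate
19 | methyl (3R,4E)-3-hydroperoxy-6-oxo-9-[(3R,6S)-6-propyl-3,6-dihydro-1,2-dioxin-3-yl]non-4-enoate | CCC[C@H]1C=C[C@@H](CCCC(=O)/C=C/[C@@H](CC(=O)OC)OO)OO1 | intermediate
20 | methyl (3R,4Z)-3-hydroperoxy-6-oxo-9-[(3R,6S)-6-propyl-3,6-dihydro-1,2-dioxin-3-yl]non-4-enoate | CCC[C@H]1C=C[C@@H](CCCC(=O)/C=C\[C@@H](CC(=O)OC)OO)OO1 | intermediate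
21 | methyl 2-[(3R)-6-hydroxy-6-{3-[(3R,6S)-6-propyl-3,6-dihydro-1,2-dioxin-3-yl]propyl}-3,6-dihydro-1,2-dioxin-3-yl]acetate (both hemiketal epimers at C6) | CCC[C@H]1C=C[C@@H](CCCC2(O)C=C[C@@H](CC(=O)OC)OO2)OO1 | intermediate
22 | methyl 2-[(3R,6S)-6-methoxy-6-{3-[(3R,6S)-6-propyl-3,6-dihydro-1,2-dioxin-3-yl]propyl}-3,6-dihydro-1,2-dioxin-3-yl]acetate | CCC[C@H]1C=C[C@@H](CCC[C@@]2(OC)C=C[C@@H](CC(=O)OC)OO2)OO1 | target

Total step count: 13. Longest linear sequence: 12 (steps 1, 2 and 4 to 13; step 3 is a one-step branch).

Steps most likely to fail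

1. Step 12 (proposed new method).
- What may go wrong: the free α-hydroperoxy aldehyde may fragment (α-cleavage through a dioxetane, or dehydration of the Kornblum–DeLaMare type) before the ylide reaches it, [2+2] cleavage of the enamine by singlet oxygen may compete with hydroperoxidation, and facial selectivity may be eroded.
- Fallback (known chemistry only), setting out from 17 and coming back to the route at 19: the amine-catalysed singlet-oxygen α-oxidation of 17 is run as a separate operation and the hydroperoxide is capped in the flask with 2-methoxypropene and PPTS to give methyl (3R)-3-[(2-methoxypropan-2-yl)peroxy]-4-oxobutanoate F1, which is isolated. Wittig reaction of this protected peroxy aldehyde with 16 (CH2Cl2, rt) should give methyl (3R,4E)-3-[(2-methoxypropan-2-yl)peroxy]-6-oxo-9-[(3R,6S)-6-propyl-3,6-dihydro-1,2-dioxin-3-yl]non-4-enoate F2. AcOH–THF–H2O then releases the hydroperoxide to give 19.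

2. Step 8.
- What may go wrong: ionisation, E2 elimination or SN2' attack at the allylic mesylates, and substitution by hydroxide followed by intramolecular etherification, may outrun the double displacement by hydroperoxide.
- Fallback, setting out from 10 and coming back at 11: a protected hydroperoxide is used stepwise under anhydrous conditions. 2-Methoxypropan-2-yl hydroperoxide F3 (from ozonolysis of 2,3-dimethylbut-2-ene in CH2Cl2–MeOH) as its caesium salt (CsOH·H2O, DMF, 0 °C, one equivalent) displaces one mesylate with inversion. This gives the two regioisomers tert-butyl (5S,6Z,8S)-8-[(2-methoxypropan-2-yl)peroxy]-5-(methanesulfonyloxy)undec-6-enoate F4 and tert-butyl (5R,6Z,8R)-5-[(2-methoxypropan-2-yl)peroxy]-8-(methanesulfonyloxy)undec-6-enoate F5. AcOH–THF–H2O unmasks them to tert-butyl (5S,6Z,8S)-8-hydroperoxy-5-(methanesulfonyloxy)undec-6-enoate F6 and tert-butyl (5R,6Z,8R)-5-hydroperoxy-8-(methanesulfonyloxy)undec-6-enoate F7. Cs2CO3 in DMF at 0 °C closes each by 6-exo-tet SN2 with inversion, so both regioisomers converge on 11.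

3. Step 13.
- What may go wrong: equilibration at C6 may favour the (6R) epimer, and prolonged irradiation in acidic methanol may cause O–O homolysis or dehydration of the hydroperoxy enone.
- Fallback, setting out from 19 and coming back at 22: the irradiation is run in MeCN without methanol or acid, and the dioxinol 21 is isolated. Its hemiketal hydroxyl is then methylated kinetically with trimethyloxonium tetrafluoroborate and 2,6-di-tert-butyl-4-methylpyridine (CH2Cl2, −40 °C). This is an anomeric O-alkylation with retention at C6 under Curtin–Hammett control, which should favour the more nucleophilic equatorial hydroxyl and hence the (6S) ketal. No new compound is made.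

Further compounds
F1 | step 12 | methyl (3R)-3-[(2-methoxypropan-2-yl)peroxy]-4-oxobutanoate | COC(=O)C[C@@H](OOC(C)(C)OC)C=O
F2 | step 12 | methyl (3R,4E)-3-[(2-methoxypropan-2-yl)peroxy]-6-oxo-9-[(3R,6S)-6-propyl-3,6-dihydro-1,2-dioxin-3-yl]non-4-enoate | CCC[C@H]1C=C[C@@H](CCCC(=O)/C=C/[C@@H](CC(=O)OC)OOC(C)(C)OC)OO1
F3 | step 8 | 2-methoxypropan-2-yl hydroperoxide | CC(C)(OC)OO
F4 | step 8 | tert-butyl (5S,6Z,8S)-8-[(2-methoxypropan-2-yl)peroxy]-5-(methanesulfonyloxy)undec-6-enoate | CCC[C@H](OOC(C)(C)OC)/C=C\[C@@H](OS(C)(=O)=O)CCCC(=O)OC(C)(C)C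
F5 | step 8 | tert-butyl (5R,6Z,8R)-5-[(2-methoxypropan-2-yl)peroxy]-8-(methanesulfonyloxy)undec-6-enoate | CCC[C@@H](OS(C)(=O)=O)/C=C\[C@H](OOC(C)(C)OC)CCCC(=O)OC(C)(C)C
F6 | step 8 | tert-butyl (5S,6Z,8S)-8-hydroperoxy-5-(methanesulfonyloxy)undec-6-enoate | CCC[C@H](OO)/C=C\[C@@H](OS(C)(=O)=O)CCCC(=O)OC(C)(C)C
F7 | step 8 | tert-butyl (5R,6Z,8R)-5-hydroperoxy-8-(methanesulfonyloxy)undec-6-enoate | CCC[C@@H](OS(C)(=O)=O)/C=C\[C@H](OO)CCCC(=O)OC(C)(C)C
F0 | step 13 | none | none
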